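**Plan**

- Numbering and enabling feature: C1 angelate carbinol, C2=C3 olefin (CH3 on C3), C4 CH2, C5 veratrate carbinol, C6 fusion CH, C7 C(OH)(i-Pr), C8 and C9 CH2, C10 methyl-bearing fusion carbon. Ring A (seven-membered) is C1–C6 plus C10; ring B (five-membered) is C6–C10. C1 lies between quaternary C10 and the C2=C3(CH3) unit, so a six-membered C1 ketone lacking C2 has one enolisable position, C3, and C2 can be inserted between C1 and C3.
- Retrosynthetic cuts, in order: C1–O (angelate, with inversion); C1–C2 and C2–C3 (C2 leaves as CH2, ring A contracts to a cyclohexanone); C5–O (veratrate); C3–C4 (enolate alkylation); C7–i-Pr; C5–C6 (aldol); C10–C1 (conjugate addition).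
- Forward order: ring B is the starting cyclopentenone. A conjugate addition/aldol attaches C1/C3 and C4/C5, i-Pr adds to C7, the cyclohexanone closes by C3→C4 alkylation (trans-hydrindanone), C2 is inserted to give ring A, and reduction, angeloylation and desilylation finish.
- Stereochemistry: C10 from the chiral copper catalyst; C6 and C5 from the aldol (aldehyde anti to the branched alkenyl group, chair transition state, anti); C7 from addition anti to the C6 side chain; C1 from hydride delivery anti to the angular methyl, then Mitsunobu inversion.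

Key step: step 11

Remark: the phosphoramidite antipode is assumed to be the one that delivers the alkenyl group to the enone face giving (S)-configured C10; its mirror image would lead into the enantiomeric series. The C3 stereocentre of 13, 14 and 16 (absent from the target) is carried as a mixture.

**Route**

Step 1
Reactants: 1 3-methylcyclopent-2-en-1-one; 2 2-bromobut-1-ene; 3 (benzyloxy)acetaldehyde
Product: 6 (5R,6S,10S)-aldol adduct [(2S,3S)-2-[(1R)-2-(benzyloxy)-1-hydroxyethyl]-3-(but-1-en-2-yl)-3-methylcyclopentan-1-one], via alkenylalane 4 (not isolated), via aluminium enolate 5 (not isolated)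
Conditions: 2, t-BuLi (2 equiv), Et2O, −78 °C; Me2AlCl, −78 → −30 °C; 1, Cu(OTf)2 (5 mol%), (S)-binaphthol-derived N,N-bis[(R)-1-phenylethyl]phosphoramidite (10 mol%), −30 °C; 3 (excess), −78 °C; aq. Rochelle salt
Reagents that add atoms: none
Why: Copper-catalysed asymmetric conjugate addition of an alkenylalane to a β-methyl cyclic enone (alkenyl transfers in preference to methyl) sets quaternary C10 under ligand control, and the regiodefined aluminium enolate 5 then adds to the aldehyde through a closed chair transition state (Zimmerman–Traxler aldol of an (E)-configured cyclic enolate, anti C5/C6) on the face opposite the branched but-1-en-2-yl group, the larger C10 substituent, which places the side chain trans to the alkenyl group as the trans ring fusion requires.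

Step 2
Reactants: 6 aldol adduct
Product: 7 (5R,6S,7R,10S)-diol [(1R,2S,3S)-2-[(1R)-2-(benzyloxy)-1-hydroxyethyl]-3-(but-1-en-2-yl)-3-methyl-1-(propan-2-yl)cyclopentan-1-ol]
Conditions: i-PrMgCl (3.5 equiv), anhydrous CeCl3, THF, −78 °C
Reagents that add atoms: isopropylmagnesium chloride, CC(C)[Mg]Cl
Why: Organocerium 1,2-addition suppresses enolisation, retro-aldol cleavage and β-hydride reduction, and the isopropyl group should enter the cyclopentanone face opposite the adjacent C6 side chain (held on the lower face in the cerium alkoxide chelate), so the new C7 hydroxyl is cis to that chain.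

Step 3
Reactants: 7 diol
Product: 8 (5R,6S,7R,10S)-acetonide (isopropylidene acetal joining O5 and O7; benzyl ether and but-1-en-2-yl group retained)
Conditions: 2,2-dimethoxypropane, PPTS (cat.), CH2Cl2, rt
Reagents that add atoms: 2,2-dimethoxypropane, COC(C)(C)OC
Why: Acid-catalysed transacetalisation joins the cis-disposed O5 and O7 in a six-membered acetal, masking both hydroxyls; the free tertiary hydroxyl would otherwise close a tetrahydrofuran onto C4 in steps 6 and 7.

Step 4
Reactants: 8 acetonide
Product: 10 ethyl ketone (C10 propanoyl group; acetonide and benzyl ether retained), via ozonide 9 (not isolated)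
Conditions: O3, CH2Cl2, −78 °C; PPh3, −78 °C → rt
Reagents that add atoms: ozone, [O-][O+]=O
Why: Ozonolysis with reductive work-up cleaves the electron-rich 1,1-disubstituted olefin much faster than ozone attacks the benzyl ether or the acetal, unmasking C1 as the ethyl ketone that already carries C3 and its methyl group.

Step 5
Reactants: 10 ethyl ketone
Product: 11 primary alcohol (C4–OH)
Conditions: H2 (1 atm), Pd/C, EtOAc, rt
Reagents that add atoms: none
Why: Hydrogenolysis of the benzyl ether over Pd/C leaves the hindered ketone and the acetal untouched.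

Step 6
Reactants: 11 primary alcohol
Product: 12 primary iodide (C4–I)
Conditions: I2, PPh3, imidazole, CH2Cl2, 0 °C → rt
Reagents that add atoms: iodine, II
Why: Appel-type iodination converts the primary alcohol into the iodide under neutral conditions that tolerate the acetal and the ketone.

Step 7
Reactants: 12 primary iodide
Product: 13 (5S,6S,7R,10S)-trans-hydrindanone acetonide (C1 ketone; C3 methyl as a mixture of epimers)
Conditions: KN(SiMe3)2, THF, −78 → 0 °C
Reagents that add atoms: none
Why: Because C10 is quaternary only the C3 enolate can form, and it displaces the primary iodide in an allowed 6-(enolendo)-exo-tet intramolecular C-alkylation (bond C3–C4) on a ring B whose C6/C10 trans relationship is already fixed; the C3 configuration is immaterial since C3 becomes sp2 in step 10.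

Step 8
Reactants: 13 trans-hydrindanone acetonide
Product: 14 (5S,6S,7R,10S)-5,7-dihydroxy trans-hydrindanone
Conditions: AcOH/H2O (4:1), 40 °C
Reagents that add atoms: none
Why: Mild acid hydrolysis removes the acetonide, which is strained by the fully substituted C7, while the tertiary alcohol and the γ-hydroxy ketone (no retro-aldol pathway) should persist.

Step 9
Reactants: 14 dihydroxy ketone; 15 3,4-dimethoxybenzoyl chloride
Product: 16 C5 veratrate of the trans-hydrindanone (C7–OH free)
Conditions: 15, pyridine, DMAP (cat.), CH2Cl2, 0 °C → rt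
Reagents that add atoms: none
Why: DMAP-catalysed acylation is selective for the secondary equatorial C5 hydroxyl over the hindered tertiary C7 hydroxyl.

Step 10
Reactants: 16 veratrate ketone
Product: 17 bis(trimethylsilyl) compound (C1–OSiMe3 with C1=C3 olefin; C7–OSiMe3; C5 veratrate)
Conditions: Me3SiOTf (3 equiv), Et3N, CH2Cl2, 0 °C → rt
Reagents that add atoms: trimethylsilyl trifluoromethanesulfonate, C[Si](C)(C)OS(=O)(=O)C(F)(F)F
Why: Soft enolisation with Me3SiOTf/Et3N silylates the ketone as its only possible enol ether (toward C3, since C10 is quaternary) and caps the tertiary hydroxyl in the same flask; the veratrate has no α-hydrogen and is inert.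

Step 11
Reactants: 17 bis(trimethylsilyl) enol ether; 18 diiodomethane
Product: 21 ring A enone (C1 ketone; C2=C3 olefin; C5 veratrate; C7–OSiMe3), via siloxycyclopropane 19 (not isolated), via β-chloro ketone 20 (not isolated)
Conditions: Et2Zn, 18, CH2Cl2, 0 °C → rt; FeCl3, DMF, 0 °C → rt; NaOAc, MeOH, 60 °C
Reagents that add atoms: none
Why: The zinc carbenoid EtZnCH2I transfers CH2 to the electron-rich tetrasubstituted enol ether C1=C3 in a concerted [2+1] addition, closing the three-membered ring C1–C2–C3 by cheletropic methylene transfer; its facial sense is irrelevant because C1 and C3 end up sp2. FeCl3 (trivalent iron) then oxidises siloxycyclopropane 19 by one electron, the shared C1–C3 bond of the bicyclo[4.1.0] unit breaks by β-scission to give the C1 ketone and a tertiary C3 radical, and this radical takes chlorine from a second FeCl3 to give 20, so ring A arises by enlargement of the six-membered ring through bond cleavage and not by an end-to-end cyclisation. NaOAc removes HCl by E1cB elimination through the acidic C2–H, which places the olefin at C2=C3 in conjugation and not toward C4 or the methyl group. The closest known reaction type is the one-carbon ring enlargement of cyclic trimethylsilyl enol ethers by Simmons–Smith cyclopropanation, FeCl3 opening and dehydrochlorination, as in the conversion of 2-methylcyclohexanone into 3-methylcyclohept-2-enone. No stereocentre that survives is created, and C5, C6, C7 and C10 are untouched. The selectivity needed is regiochemical: quaternary C10 allows only the C1=C3 enol ether, scission of the internal bond is favoured by strain release and the tertiary radical, and the veratrate (arene deactivated by its acyl group) and the tertiary silyl ether are expected to be inert.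

Step 12
Reactants: 21 ring A enone
Product: 22 (1S)-allylic alcohol (C1–OH cis to the C10 methyl; C5 veratrate; C7–OSiMe3)
Conditions: NaBH4, CeCl3·7H2O, MeOH, −40 °C
Reagents that add atoms: none
Why: In this Luche 1,2-reduction the hydride should attack C1 on the face opposite the pseudo-axial C10 methyl group (steric and torsional control, as for ketones flanked by an angular methyl), giving the alcohol with OH cis to that methyl.

Step 13
Reactants: 22 (1S)-allylic alcohol; 23 angelic acid [(Z)-2-methylbut-2-enoic acid]
Product: 24 (1R)-angelate (C5 veratrate; C7–OSiMe3)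
Conditions: 23, PPh3, DIAD, toluene, 0 °C → rt
Reagents that add atoms: none
Why: Mitsunobu esterification displaces the oxyphosphonium group by SN2 with inversion at C1, the carboxylate entering from the open face anti to the C10 methyl; the neutral conditions preserve the (Z)-olefin of the angelate, SN2' attack is blocked because C3 is fully substituted, and the tertiary silyl ether is unreactive.

Step 14
Reactants: 24 angelate silyl ether
Product: 25 target compound
Conditions: HF·pyridine, pyridine, THF, 0 °C
Reagents that add atoms: none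
Why: Fluoride-mediated cleavage of the tertiary trimethylsilyl ether (driven by the Si–F bond) under buffered conditions leaves both esters and the allylic system intact.

**Compound list**

1 | 3-methylcyclopent-2-en-1-one | CC1=CC(=O)CC1 | starting material
2 | 2-bromobut-1-ene | C=C(Br)CC | starting material
3 | (benzyloxy)acetaldehyde | O=CCOCc1ccccc1 | starting material
4 | (but-1-en-2-yl)dimethylaluminium | C=C(CC)[Al](C)C | intermediate (not isolated)
5 | dimethylaluminium enolate of (S)-3-(but-1-en-2-yl)-3-methylcyclopentanone (C7–O–Al, C6=C7) | C[Al](C)OC1=C[C@](C(=C)CC)(C)CC1 | intermediate (not isolated)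
6 | (2S,3S)-2-[(1R)-2-(benzyloxy)-1-hydroxyethyl]-3-(but-1-en-2-yl)-3-methylcyclopentan-1-one | c1ccccc1COC[C@H](O)[C@@H]2[C@](C(=C)CC)(C)CCC2=O | intermediate
7 | (1R,2S,3S)-2-[(1R)-2-(benzyloxy)-1-hydroxyethyl]-3-(but-1-en-2-yl)-3-methyl-1-(propan-2-yl)cyclopentan-1-ol | c1ccccc1COC[C@H](O)[C@@H]2[C@](C(=C)CC)(C)CC[C@@]2(O)C(C)C | intermediate
8 | acetonide of 7 (isopropylidene acetal across O5 and O7) | c1ccccc1COC[C@H](O3)[C@@H]2[C@](C(=C)CC)(C)CC[C@@]2(OC3(C)C)C(C)C | intermediate
9 | ozonide of 8 (3-ethyl-1,2,4-trioxolan-3-yl group on C10) | c1ccccc1COC[C@H](O3)[C@@H]2[C@](C4(CC)OCOO4)(C)CC[C@@]2(OC3(C)C)C(C)C | intermediate (not isolated)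
10 | ethyl ketone (C10 propanoyl; acetonide; benzyl ether) | c1ccccc1COC[C@H](O3)[C@@H]2[C@](C(=O)CC)(C)CC[C@@]2(OC3(C)C)C(C)C | intermediate
11 | primary alcohol (C4–OH; C10 propanoyl; acetonide) | OC[C@H](O3)[C@@H]2[C@](C(=O)CC)(C)CC[C@@]2(OC3(C)C)C(C)C | intermediate
12 | primary iodide (C4–I; C10 propanoyl; acetonide) | IC[C@H](O3)[C@@H]2[C@](C(=O)CC)(C)CC[C@@]2(OC3(C)C)C(C)C | intermediate
13 | (5S,6S,7R,10S)-trans-hydrindanone acetonide (C1 ketone, C3 methyl, C3 epimers) | O=C1C(C)C[C@H](O3)[C@@H]2[C@]1(C)CC[C@@]2(OC3(C)C)C(C)C | intermediate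
14 | (5S,6S,7R,10S)-5,7-dihydroxy trans-hydrindanone (C3 epimers) | O=C1C(C)C[C@H](O)[C@@H]2[C@]1(C)CC[C@@]2(O)C(C)C | intermediate
15 | 3,4-dimethoxybenzoyl chloride | COc1ccc(cc1OC)C(Cl)=O | starting material
16 | C5 veratrate of 14 (C7–OH free, C3 epimers) | O=C1C(C)C[C@H](OC(=O)c3ccc(OC)c(OC)c3)[C@@H]2[C@]1(C)CC[C@@]2(O)C(C)C | intermediate
17 | trans-hydrindanone trimethylsilyl enol ether (C1–OSiMe3, C1=C3) with C5 veratrate and C7–OSiMe3 | C[Si](C)(C)OC1=C(C)C[C@H](OC(=O)c3ccc(OC)c(OC)c3)[C@@H]2[C@]1(C)CC[C@@]2(O[Si](C)(C)C)C(C)C | intermediate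
18 | diiodomethane | ICI | starting material
19 | siloxycyclopropane (C1–C2–C3 three-membered ring; C1–OSiMe3) | C[Si](C)(C)OC13CC3(C)C[C@H](OC(=O)c4ccc(OC)c(OC)c4)[C@@H]2[C@]1(C)CC[C@@]2(O[Si](C)(C)C)C(C)C | intermediate (not isolated)
20 | β-chloro ketone (ring A, C1 ketone, C3 chloro and methyl) | O=C1CC(Cl)(C)C[C@H](OC(=O)c3ccc(OC)c(OC)c3)[C@@H]2[C@]1(C)CC[C@@]2(O[Si](C)(C)C)C(C)C | intermediate (not isolated)
21 | ring A enone (C1 ketone, C2=C3) with C5 veratrate and C7–OSiMe3 | O=C1C=C(C)C[C@H](OC(=O)c3ccc(OC)c(OC)c3)[C@@H]2[C@]1(C)CC[C@@]2(O[Si](C)(C)C)C(C)C | intermediate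
22 | (1S)-allylic alcohol (OH cis to C10 methyl) | O[C@H]1C=C(C)C[C@H](OC(=O)c3ccc(OC)c(OC)c3)[C@@H]2[C@]1(C)CC[C@@]2(O[Si](C)(C)C)C(C)C | intermediate
23 | angelic acid [(Z)-2-methylbut-2-enoic acid] | C/C=C(/C)C(=O)O | starting material
24 | (1R)-angelate with C5 veratrate and C7–OSiMe3 | C/C=C(/C)C(=O)O[C@@H]1C=C(C)C[C@H](OC(=O)c3ccc(OC)c(OC)c3)[C@@H]2[C@]1(C)CC[C@@]2(O[Si](C)(C)C)C(C)C | intermediate
25 | CNP0142353.1, (1R,5S,6S,7R,10S) in the numbering above | C/C=C(/C)C(=O)O[C@@H]1C=C(C)C[C@H](OC(=O)c2ccc(OC)c(OC)c2)[C@@H]2[C@]1(C)CC[C@@]2(O)C(C)C | target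

**Step count**

Total: 14 steps. Longest linear sequence: 14 steps (from 1 to 25).

**Steps most likely to fail, with fallbacks**

Step 1. The aldehyde may add to enolate 5 with poor facial discrimination between the but-1-en-2-yl and methyl groups on C10, and alkenyl transfer to the five-membered enone may be poorly enantioselective. The fallback sets out from 1 and uses a much bulkier, silicon-bearing alkenyl group. Conjugate addition of diisobutyl[1-(trimethylsilyl)ethenyl]alane (from ethynyltrimethylsilane and i-Bu2AlH) under Cu(OTf)2 with a chiral sulfonate-bearing N-heterocyclic carbene ligand, then trapping with 3, should give the 1-(trimethylsilyl)ethenyl aldol F1. CeCl3/i-PrMgCl would give the diol F2, and 2,2-dimethoxypropane/PPTS the acetonide F3. Iododesilylation with N-iodosuccinimide would give the alkenyl iodide F4, and Negishi coupling with Et2Zn and Pd(dppf)Cl2 installs the ethyl group and returns to 8.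

Step 11. Cyclopropanation of the hindered tetrasubstituted enol ether may stall, or the arene or silyl ether may be attacked during the FeCl3 stage. The fallback sets out from 16 and inserts C2 by diazo homologation. Me3SiCHN2 with AlMe3 in CH2Cl2 should bring about migration of the less substituted C3 to give the C2-silylated seven-membered ketone F5, which is protodesilylated on acidic work-up to the saturated ring A ketone F6. Me3SiOTf/Et3N would give the bis(trimethylsilyl) compound F7 (enol ether C1=C2, the only enolisable side), and dehydrosilylation with Pd(OAc)2 in MeCN (Saegusa–Ito oxidation) returns to 21.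

Step 13. Displacement at the hindered allylic carbinol flanked by quaternary C10 may be slow with the weakly acidic angelic acid, allowing elimination or ionisation, and the angelate may isomerise toward the tiglate. The fallback sets out from 22 and separates inversion from angeloylation. Mitsunobu reaction with the more acidic 4-nitrobenzoic acid (PPh3, DIAD) should give the inverted (1R)-4-nitrobenzoate F8. K2CO3 in MeOH at 0 °C cleaves this activated ester in preference to the electron-rich veratrate, giving the (1R)-alcohol F9. Acylation with retention by the mixed anhydride of 23 and 2,4,6-trichlorobenzoyl chloride (Et3N, toluene, 80 °C, Yamaguchi conditions) returns to 24.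

**Further compounds**

F1 | step 1 | (2S,3S)-2-[(1R)-2-(benzyloxy)-1-hydroxyethyl]-3-methyl-3-[1-(trimethylsilyl)ethenyl]cyclopentan-1-one | c1ccccc1COC[C@H](O)[C@@H]2[C@](C(=C)[Si](C)(C)C)(C)CCC2=O
F2 | step 1 | diol from F1 (C7 hydroxyl and isopropyl, same configuration as 7) | c1ccccc1COC[C@H](O)[C@@H]2[C@](C(=C)[Si](C)(C)C)(C)CC[C@@]2(O)C(C)C
F3 | step 1 | acetonide of F2 | c1ccccc1COC[C@H](O3)[C@@H]2[C@](C(=C)[Si](C)(C)C)(C)CC[C@@]2(OC3(C)C)C(C)C
F4 | step 1 | 1-iodoethenyl analogue of 8 | c1ccccc1COC[C@H](O3)[C@@H]2[C@](C(=C)I)(C)CC[C@@]2(OC3(C)C)C(C)C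
F5 | step 11 | C2-trimethylsilyl ring A ketone (C5 veratrate, C7–OH) | O=C1C([Si](C)(C)C)C(C)C[C@H](OC(=O)c3ccc(OC)c(OC)c3)[C@@H]2[C@]1(C)CC[C@@]2(O)C(C)C
F6 | step 11 | saturated ring A ketone (C1 ketone, C3 methyl, C5 veratrate, C7–OH) | O=C1CC(C)C[C@H](OC(=O)c3ccc(OC)c(OC)c3)[C@@H]2[C@]1(C)CC[C@@]2(O)C(C)C
F7 | step 11 | bis(trimethylsilyl) compound of F6 (C1–OSiMe3, C1=C2; C7–OSiMe3) | C[Si](C)(C)OC1=CC(C)C[C@H](OC(=O)c3ccc(OC)c(OC)c3)[C@@H]2[C@]1(C)CC[C@@]2(O[Si](C)(C)C)C(C)C
F8 | step 13 | (1R)-4-nitrobenzoate (C5 veratrate, C7–OSiMe3) | O=C(c3ccc(cc3)[N+](=O)[O-])O[C@@H]1C=C(C)C[C@H](OC(=O)c4ccc(OC)c(OC)c4)[C@@H]2[C@]1(C)CC[C@@]2(O[Si](C)(C)C)C(C)C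
F9 | step 13 | (1R)-allylic alcohol (C1 epimer of 22) | O[C@@H]1C=C(C)C[C@H](OC(=O)c3ccc(OC)c(OC)c3)[C@@H]2[C@]1(C)CC[C@@]2(O[Si](C)(C)C)C(C)C
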